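The cyclohexane is disconnected across C3–C4, the two ring carbons that end up bearing Cl and Br. Because this bond lies far from the carbinol carbon C1, C1 can be made first as an open-chain quaternary centre by a tartrate-controlled epoxidation and only then tied into the ring. One ring-closing metathesis joins the allyl and 3-methylbut-3-enyl arms of a (2S)-2-silyloxypentenol, giving the six-membered ring with the C3=C4 alkene and the C4 methyl in place. The precursor is an acyclic 1,7-diene whose tertiary oxygen is capped as a trimethylsilyl ether and whose CH2OH is free; that CH2OH later relays C1 to C3 and C4 and then becomes the side-chain anchor.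

Key step: step 5

Remark: ring atoms are numbered C1 (carbinol carbon), C3 (CHCl) and C4 (CBr(CH3)); both tartrate-mediated steps are assumed to follow the usual Katsuki–Sharpless facial rule, which here means that D-(−)-tartrate gives the (R)-epoxide in step 2 and L-(+)-tartrate leaves the (R)-carbinol in step 11.

Step 1
Reactants: 1 2-methylprop-2-en-1-ol; 2 3-chloro-2-methylprop-1-ene
Product: 4 5-methyl-2-methylidenehex-5-en-1-ol, via dilithiated methallyl alcohol 3 (not isolated)
Conditions: n-BuLi (2.2 equiv), TMEDA, Et2O, 0 °C to rt; then 2, THF, −78 °C to rt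
Reagents that add atoms: none
Why: Double deprotonation gives the O,C-dilithio species, whose allylic carbon is the more nucleophilic site and is alkylated by the allylic chloride (direct and allylic-transposed substitution give the same product), a dianion alkylation that installs the 3-methylbut-3-enyl arm in one operation.

Step 2
Reactants: 4 5-methyl-2-methylidenehex-5-en-1-ol
Product: 5 [(2R)-2-(3-methylbut-3-en-1-yl)oxiran-2-yl]methanol
Conditions: Ti(OiPr)4 (10 mol %), D-(−)-diisopropyl tartrate (12 mol %), t-BuOOH (2 equiv), 4 Å MS, CH2Cl2, −20 °C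
Reagents that add atoms: tert-butyl hydroperoxide, CC(C)(C)OO
Why: Katsuki–Sharpless asymmetric epoxidation: the titanium tartrate binds the allylic alkoxide, so only the hydroxyl-bearing 1,1-disubstituted alkene is oxidised, and the D-(−)-tartrate ligand selects the enantioface that gives the (R)-epoxide, whose quaternary carbon becomes C1.

Step 3
Reactants: 5 [(2R)-2-(3-methylbut-3-en-1-yl)oxiran-2-yl]methanol; 6 vinylmagnesium bromide
Product: 7 (2S)-2-(3-methylbut-3-en-1-yl)pent-4-ene-1,2-diol
Conditions: 6 (3 equiv), CuBr·SMe2 (10 mol %), THF, −30 to 0 °C; aq. NH4Cl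
Reagents that add atoms: none
Why: Copper-catalysed SN2 opening of the 2,2-disubstituted epoxide by the vinyl nucleophile occurs at the unsubstituted CH2, which becomes the allyl arm, while the quaternary centre is untouched (R becomes S only through the change in priorities, and a Payne shift of the alkoxide would regenerate the same enantiomer).

Step 4
Reactants: 7 (2S)-2-(3-methylbut-3-en-1-yl)pent-4-ene-1,2-diol
Product: 9 (2S)-2-(3-methylbut-3-en-1-yl)-2-[(trimethylsilyl)oxy]pent-4-en-1-ol, via bis(trimethylsilyl) ether 8 (not isolated)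
Conditions: TMSCl (2.5 equiv), imidazole, CH2Cl2, 0 °C; then MeOH, K2CO3 (cat.), 0 °C
Reagents that add atoms: chlorotrimethylsilane, C[Si](C)(C)Cl
Why: Exhaustive silylation followed by base-catalysed methanolysis, which removes a primary trimethylsilyl ether far faster than a tertiary one, leaves only the tertiary oxygen capped, so that CH2OH is the single oxygen nucleophile available in step 6.

Step 5
Reactants: 9 (2S)-2-(3-methylbut-3-en-1-yl)-2-[(trimethylsilyl)oxy]pent-4-en-1-ol
Product: 10 [(1S)-4-methyl-1-[(trimethylsilyl)oxy]cyclohex-3-en-1-yl]methanol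
Conditions: second-generation Grubbs catalyst RuCl2(=CHPh)(H2IMes)(PCy3) (3 mol %), CH2Cl2 (0.02 M), 40 °C
Reagents that add atoms: none
Why: Ring-closing olefin metathesis: the ruthenium benzylidene initiates on the unhindered allyl terminus, the resulting alkylidene adds across the 1,1-disubstituted alkene of the other arm in a [2+2] step, and cycloreversion of the ruthenacyclobutane releases the cyclohexene while ethene leaves the solution. The closest known reaction type is the metathesis closure of a monosubstituted onto a 1,1-disubstituted alkene to give a trisubstituted cyclohexene. The ring is closed by joining the two alkene termini of an octa-1,7-diene, so the new C3=C4 bond is endocyclic in a six-membered carbocycle with the methyl already on C4. No stereocentre is created; C1 is carried unchanged from step 2. The step needs ring closure to win over cross-metathesis oligomers, which the quaternary silyloxy carbon (Thorpe–Ingold compression), the strain-free six-membered ring and moderate dilution should secure, and the free primary hydroxyl and the silyl ether are spectators for this catalyst.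

Step 6
Reactants: 10 [(1S)-4-methyl-1-[(trimethylsilyl)oxy]cyclohex-3-en-1-yl]methanol
Product: 11 trimethyl{[(1S,4S,6S)-6-chloro-1-methyl-2-oxabicyclo[2.2.2]octan-4-yl]oxy}silane
Conditions: N-chlorosuccinimide (1.1 equiv), Ph3P=S (5 mol %), CH2Cl2, −20 to 0 °C, dark
Reagents that add atoms: N-chlorosuccinimide, O=C1CCC(=O)N1Cl
Why: Chloroetherification: Cl+ transfer from the Lewis-base-activated N-chloroimide to C3=C4 is captured by the CH2OH oxygen at the tertiary carbon C4 (Markovnikov, six-membered closure of the cineole type), which is only possible on the ring face that carries CH2OH, so anti addition fixes Cl on C3 on the opposite face and C1 thereby controls both new centres.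

Step 7
Reactants: 11 trimethyl{[(1S,4S,6S)-6-chloro-1-methyl-2-oxabicyclo[2.2.2]octan-4-yl]oxy}silane
Product: 12 (1S,3S,4S)-4-bromo-3-chloro-1-(hydroxymethyl)-4-methylcyclohexan-1-ol
Conditions: BBr3 (2.2 equiv), CH2Cl2, −78 to −20 °C; aq. NaHCO3
Reagents that add atoms: boron tribromide, BrB(Br)Br
Why: Lewis-acid ether cleavage: BBr3 activates the bridging oxygen, the tertiary C4–O bond ionises with help from the antiperiplanar C3–Cl (chloronium-like ion), and bromide enters at C4 from the face the oxygen left, giving the trans-diaxial bromochloride with net retention, while the same reagent removes the trimethylsilyl group and C1 is spared because it is a bridgehead before ring opening and part of a cyclic borate next to an oxygenated CH2 afterwards.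

Step 8
Reactants: 12 (1S,3S,4S)-4-bromo-3-chloro-1-(hydroxymethyl)-4-methylcyclohexan-1-ol
Product: 13 (1S,3S,4S)-4-bromo-3-chloro-4-methyl-1-[(triethylsilyl)oxy]-1-{[(triethylsilyl)oxy]methyl}cyclohexane
Conditions: TESOTf (2.5 equiv), 2,6-lutidine, CH2Cl2, −78 to 0 °C
Reagents that add atoms: triethylsilyl trifluoromethanesulfonate, CC[Si](CC)(CC)OS(=O)(=O)C(F)(F)F
Why: Silylation with the silyl triflate and a hindered pyridine base caps both hydroxyls, the tertiary one included, under conditions too mild and too weakly basic to disturb the tertiary bromide.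

Step 9
Reactants: 13 (1S,3S,4S)-4-bromo-3-chloro-4-methyl-1-[(triethylsilyl)oxy]-1-{[(triethylsilyl)oxy]methyl}cyclohexane
Product: 14 (1S,3S,4S)-4-bromo-3-chloro-4-methyl-1-[(triethylsilyl)oxy]cyclohexane-1-carbaldehyde
Conditions: (COCl)2, DMSO, CH2Cl2, −78 to −35 °C; then Et3N, −78 to 0 °C
Reagents that add atoms: none
Why: Swern oxidation applied directly to the bis-silyl ether: the chlorosulfonium reagent cleaves and oxidises the primary triethylsilyl ether, the hindered tertiary one is inert, and the aldehyde formed has no α-hydrogen and so cannot epimerise or enolise.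

Step 10
Reactants: 15 3-[(tert-butyldimethylsilyl)oxy]propanal; 16 isopropenylmagnesium bromide
Product: 17 rac-5-[(tert-butyldimethylsilyl)oxy]-2-methylpent-1-en-3-ol
Conditions: THF, −78 to 0 °C; aq. NH4Cl
Reagents that add atoms: none
Why: Grignard addition of the alkenyl nucleophile to the aldehyde gives the racemic 2-methyl-substituted secondary allylic alcohol needed for resolution.

Step 11
Reactants: 17 rac-5-[(tert-butyldimethylsilyl)oxy]-2-methylpent-1-en-3-ol
Product: 18 (3R)-5-[(tert-butyldimethylsilyl)oxy]-2-methylpent-1-en-3-ol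
Conditions: Ti(OiPr)4 (0.2 equiv), L-(+)-diisopropyl tartrate (0.24 equiv), t-BuOOH (0.6 equiv), 4 Å MS, CH2Cl2, −20 °C
Reagents that add atoms: none
Why: Katsuki–Sharpless kinetic resolution: with the L-(+)-tartrate catalyst the (S)-alcohol is epoxidised much faster than its enantiomer, so stopping the oxidation slightly past half conversion should leave the (R)-alcohol in high enantiomeric purity, which sets the side-chain carbinol.

Step 12
Reactants: 18 (3R)-5-[(tert-butyldimethylsilyl)oxy]-2-methylpent-1-en-3-ol
Product: 19 (3R)-3,5-bis[(tert-butyldimethylsilyl)oxy]-2-methylpent-1-ene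
Conditions: TBSCl, imidazole, DMF, rt
Reagents that add atoms: tert-butyldimethylsilyl chloride, CC(C)(C)[Si](C)(C)Cl
Why: Standard silyl ether formation on the secondary allylic hydroxyl; the stereocentre is not involved.

Step 13
Reactants: 19 (3R)-3,5-bis[(tert-butyldimethylsilyl)oxy]-2-methylpent-1-ene
Product: 20 (3R)-3-[(tert-butyldimethylsilyl)oxy]-4-methylpent-4-en-1-ol
Conditions: camphorsulfonic acid (10 mol %), MeOH/CH2Cl2, 0 °C
Reagents that add atoms: none
Why: Acid-catalysed methanolysis cleaves the unhindered primary silyl ether much faster than the secondary one flanked by the isopropenyl group (selective desilylation).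

Step 14
Reactants: 20 (3R)-3-[(tert-butyldimethylsilyl)oxy]-4-methylpent-4-en-1-ol
Product: 21 {[(3R)-5-bromo-2-methylpent-1-en-3-yl]oxy}(tert-butyl)dimethylsilane
Conditions: CBr4, PPh3, CH2Cl2, 0 °C
Reagents that add atoms: carbon tetrabromide, BrC(Br)(Br)Br
Why: Appel bromination converts the primary alcohol into the bromide under neutral conditions that leave the allylic silyl ether and the alkene alone.

Step 15
Reactants: 14 (1S,3S,4S)-4-bromo-3-chloro-4-methyl-1-[(triethylsilyl)oxy]cyclohexane-1-carbaldehyde; 21 {[(3R)-5-bromo-2-methylpent-1-en-3-yl]oxy}(tert-butyl)dimethylsilane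
Product: 23 (4R)-1-[(1S,3S,4S)-4-bromo-3-chloro-4-methyl-1-[(triethylsilyl)oxy]cyclohexyl]-4-[(tert-butyldimethylsilyl)oxy]-5-methylhex-5-en-1-ol (both C1 epimers of the hexenol chain), via alkylmagnesium bromide 22 (not isolated)
Conditions: 21 (1.5 equiv), Mg turnings (1,2-dibromoethane activation), THF, rt; then 14, THF, −78 to −20 °C; aq. NH4Cl
Reagents that add atoms: none
Why: Magnesium insertion gives the primary alkyl Grignard reagent, which should add to the non-enolisable aldehyde at low temperature far faster than it can attack the tertiary bromide or the secondary chloride (Grignard addition); the new carbinol centre forms as a mixture that step 16 erases.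

Step 16
Reactants: 23 (4R)-1-[(1S,3S,4S)-4-bromo-3-chloro-4-methyl-1-[(triethylsilyl)oxy]cyclohexyl]-4-[(tert-butyldimethylsilyl)oxy]-5-methylhex-5-en-1-ol
Product: 24 (4R)-1-[(1S,3S,4S)-4-bromo-3-chloro-4-methyl-1-[(triethylsilyl)oxy]cyclohexyl]-4-[(tert-butyldimethylsilyl)oxy]-5-methylhex-5-en-1-one
Conditions: Dess–Martin periodinane, NaHCO3, CH2Cl2, 0 °C to rt
Reagents that add atoms: none
Why: Dess–Martin oxidation of the secondary alcohol to the ketone under buffered, non-basic conditions that the halides and silyl ethers tolerate.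

Step 17
Reactants: 24 (4R)-1-[(1S,3S,4S)-4-bromo-3-chloro-4-methyl-1-[(triethylsilyl)oxy]cyclohexyl]-4-[(tert-butyldimethylsilyl)oxy]-5-methylhex-5-en-1-one
Product: 25 (3R)-6-[(1S,3S,4S)-4-bromo-3-chloro-4-methyl-1-[(triethylsilyl)oxy]cyclohexyl]-3-[(tert-butyldimethylsilyl)oxy]-2-methylhepta-1,6-diene
Conditions: Cp2TiMe2 (3 equiv), toluene/THF, 65 °C, dark
Reagents that add atoms: dimethyltitanocene Cp2TiMe2, C[Ti](C)(C1C=CC=C1)C1C=CC=C1
Why: Petasis methylenation: thermolysis of Cp2TiMe2 gives Cp2Ti=CH2, which converts the hindered ketone into the 1,1-disubstituted alkene through an oxatitanacyclobutane, and being neither basic nor Lewis acidic it should spare the enolisable position and the tertiary bromide.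

Step 18
Reactants: 25 (3R)-6-[(1S,3S,4S)-4-bromo-3-chloro-4-methyl-1-[(triethylsilyl)oxy]cyclohexyl]-3-[(tert-butyldimethylsilyl)oxy]-2-methylhepta-1,6-diene
Product: 26 (1S,3S,4S)-4-bromo-3-chloro-1-[(5R)-5-hydroxy-6-methylhepta-1,6-dien-2-yl]-4-methylcyclohexan-1-ol
Conditions: HF·pyridine, pyridine, THF, 0 °C to rt
Reagents that add atoms: none
Why: Fluoride-driven cleavage of both silicon–oxygen bonds under pyridine-buffered conditions releases the two hydroxyls without ionising the tertiary allylic carbinol or the tertiary bromide (global desilylation).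

Compound list
1 | 2-methylprop-2-en-1-ol | C=C(C)CO | starting material
2 | 3-chloro-2-methylprop-1-ene | C=C(C)CCl | starting material
3 | dilithiated methallyl alcohol (lithium 2-(lithiomethyl)prop-2-en-1-olate) | [Li]CC(=C)CO[Li] | intermediate
4 | 5-methyl-2-methylidenehex-5-en-1-ol | C=C(C)CCC(=C)CO | intermediate
5 | [(2R)-2-(3-methylbut-3-en-1-yl)oxiran-2-yl]methanol | OC[C@]1(CCC(C)=C)CO1 | intermediate
6 | vinylmagnesium bromide | C=C[Mg]Br | starting material
7 | (2S)-2-(3-methylbut-3-en-1-yl)pent-4-ene-1,2-diol | OC[C@@](O)(CC=C)CCC(C)=C | intermediate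
8 | (2S)-2-(3-methylbut-3-en-1-yl)-1,2-bis[(trimethylsilyl)oxy]pent-4-ene | C[Si](C)(C)OC[C@@](O[Si](C)(C)C)(CC=C)CCC(C)=C | intermediate
9 | (2S)-2-(3-methylbut-3-en-1-yl)-2-[(trimethylsilyl)oxy]pent-4-en-1-ol | OC[C@@](O[Si](C)(C)C)(CC=C)CCC(C)=C | intermediate
10 | [(1S)-4-methyl-1-[(trimethylsilyl)oxy]cyclohex-3-en-1-yl]methanol | OC[C@]1(O[Si](C)(C)C)CCC(C)=CC1 | intermediate
11 | trimethyl{[(1S,4S,6S)-6-chloro-1-methyl-2-oxabicyclo[2.2.2]octan-4-yl]oxy}silane | C2[C@]1(O[Si](C)(C)C)CC[C@](C)(O2)[C@@H](Cl)C1 | intermediate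
12 | (1S,3S,4S)-4-bromo-3-chloro-1-(hydroxymethyl)-4-methylcyclohexan-1-ol | OC[C@]1(O)CC[C@](C)(Br)[C@@H](Cl)C1 | intermediate
13 | (1S,3S,4S)-4-bromo-3-chloro-4-methyl-1-[(triethylsilyl)oxy]-1-{[(triethylsilyl)oxy]methyl}cyclohexane | CC[Si](CC)(CC)OC[C@]1(O[Si](CC)(CC)CC)CC[C@](C)(Br)[C@@H](Cl)C1 | intermediate
14 | (1S,3S,4S)-4-bromo-3-chloro-4-methyl-1-[(triethylsilyl)oxy]cyclohexane-1-carbaldehyde | O=C[C@]1(O[Si](CC)(CC)CC)CC[C@](C)(Br)[C@@H](Cl)C1 | intermediate
15 | 3-[(tert-butyldimethylsilyl)oxy]propanal | O=CCCO[Si](C)(C)C(C)(C)C | starting material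
16 | isopropenylmagnesium bromide (prop-1-en-2-ylmagnesium bromide) | C=C(C)[Mg]Br | starting material
17 | rac-5-[(tert-butyldimethylsilyl)oxy]-2-methylpent-1-en-3-ol | C=C(C)C(O)CCO[Si](C)(C)C(C)(C)C | intermediate
18 | (3R)-5-[(tert-butyldimethylsilyl)oxy]-2-methylpent-1-en-3-ol | C=C(C)[C@H](O)CCO[Si](C)(C)C(C)(C)C | intermediate
19 | (3R)-3,5-bis[(tert-butyldimethylsilyl)oxy]-2-methylpent-1-ene | C=C(C)[C@H](O[Si](C)(C)C(C)(C)C)CCO[Si](C)(C)C(C)(C)C | intermediate
20 | (3R)-3-[(tert-butyldimethylsilyl)oxy]-4-methylpent-4-en-1-ol | C=C(C)[C@H](O[Si](C)(C)C(C)(C)C)CCO | intermediate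
21 | {[(3R)-5-bromo-2-methylpent-1-en-3-yl]oxy}(tert-butyl)dimethylsilane | C=C(C)[C@H](O[Si](C)(C)C(C)(C)C)CCBr | intermediate
22 | [(3R)-3-[(tert-butyldimethylsilyl)oxy]-4-methylpent-4-en-1-yl]magnesium bromide | C=C(C)[C@H](O[Si](C)(C)C(C)(C)C)CC[Mg]Br | intermediate
23 | (4R)-1-[(1S,3S,4S)-4-bromo-3-chloro-4-methyl-1-[(triethylsilyl)oxy]cyclohexyl]-4-[(tert-butyldimethylsilyl)oxy]-5-methylhex-5-en-1-ol (both C1 epimers) | C=C(C)[C@H](O[Si](C)(C)C(C)(C)C)CCC(O)[C@]1(O[Si](CC)(CC)CC)CC[C@](C)(Br)[C@@H](Cl)C1 | intermediate
24 | (4R)-1-[(1S,3S,4S)-4-bromo-3-chloro-4-methyl-1-[(triethylsilyl)oxy]cyclohexyl]-4-[(tert-butyldimethylsilyl)oxy]-5-methylhex-5-en-1-one | C=C(C)[C@H](O[Si](C)(C)C(C)(C)C)CCC(=O)[C@]1(O[Si](CC)(CC)CC)CC[C@](C)(Br)[C@@H](Cl)C1 | intermediate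
25 | (3R)-6-[(1S,3S,4S)-4-bromo-3-chloro-4-methyl-1-[(triethylsilyl)oxy]cyclohexyl]-3-[(tert-butyldimethylsilyl)oxy]-2-methylhepta-1,6-diene | C=C(C)[C@H](O[Si](C)(C)C(C)(C)C)CCC(=C)[C@]1(O[Si](CC)(CC)CC)CC[C@](C)(Br)[C@@H](Cl)C1 | intermediate
26 | (1S,3S,4S)-4-bromo-3-chloro-1-[(5R)-5-hydroxy-6-methylhepta-1,6-dien-2-yl]-4-methylcyclohexan-1-ol | C=C(C)[C@H](O)CCC(=C)[C@]1(O)CC[C@](C)(Br)[C@@H](Cl)C1 | target

Total step count: 18. Longest linear sequence: 13 steps (steps 1–9 and 15–18); the side-chain branch (steps 10–14) joins at step 15.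

Steps most likely to fail

Step 6. The chloronium ion may lose an allylic proton (ene-type allylic chlorination), or chloride may add before the hydroxyl closes the ring. The fallback replaces halonium chemistry by alkoxymercuration and sets out from 10. Cyclisation with Hg(OAc)2 in CH2Cl2, followed by exchange with aqueous NaCl, should give chloro[(1S,4S,6S)-1-methyl-4-[(trimethylsilyl)oxy]-2-oxabicyclo[2.2.2]octan-6-yl]mercury F1, formed in the same anti, Markovnikov sense with HgCl where chlorine is wanted. Electrophilic chlorodemercuration with Cl2 in pyridine, which is expected to proceed with retention at carbon when radical chains are suppressed, would then return to the route at 11.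

Step 7. Ionisation under the strongly Lewis acidic boron halide may end in proton loss (elimination), in bromide entering at C3 with migration of chlorine, or in ionisation at C1. The fallback is an acylative ether cleavage and sets out from 11. Acetyl bromide with catalytic ZnBr2 in CH2Cl2 at 0 °C would acylate the bridging oxygen and turn the silyl ether into an acetate. The same chlorine-assisted bromide capture should then give [(1S,3S,4S)-1-acetoxy-4-bromo-3-chloro-4-methylcyclohexyl]methyl acetate F2, with no free Lewis acid at C1. Reduction of both acetates with i-Bu2AlH at −78 °C would return to the route at 12.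

Step 17. Methylenation of the hindered, doubly flanked ketone may be slow at a temperature where thermal dehydrohalogenation or enolisation begins to compete. The fallback is a Peterson olefination and sets out from 24. Addition of Me3SiCH2Li in the presence of CeCl3 (THF, −78 °C), a weakly basic nucleophile suited to hindered enolisable ketones, should give the β-hydroxysilane (5R)-2-[(1S,3S,4S)-4-bromo-3-chloro-4-methyl-1-[(triethylsilyl)oxy]cyclohexyl]-5-[(tert-butyldimethylsilyl)oxy]-6-methyl-1-(trimethylsilyl)hept-6-en-2-ol F3. HF·pyridine would then effect the acid-type Peterson elimination and cleave both silyl ethers in the same flask, so the fallback comes back at the target 26.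

Further compounds
F1 | step 6 | chloro[(1S,4S,6S)-1-methyl-4-[(trimethylsilyl)oxy]-2-oxabicyclo[2.2.2]octan-6-yl]mercury | C2[C@]1(O[Si](C)(C)C)CC[C@](C)(O2)[C@@H]([Hg]Cl)C1
F2 | step 7 | [(1S,3S,4S)-1-acetoxy-4-bromo-3-chloro-4-methylcyclohexyl]methyl acetate | CC(=O)OC[C@]1(OC(C)=O)CC[C@](C)(Br)[C@@H](Cl)C1
F3 | step 17 | (5R)-2-[(1S,3S,4S)-4-bromo-3-chloro-4-methyl-1-[(triethylsilyl)oxy]cyclohexyl]-5-[(tert-butyldimethylsilyl)oxy]-6-methyl-1-(trimethylsilyl)hept-6-en-2-ol | C=C(C)[C@H](O[Si](C)(C)C(C)(C)C)CCC(O)(C[Si](C)(C)C)[C@]1(O[Si](CC)(CC)CC)CC[C@](C)(Br)[C@@H](Cl)C1
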